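Assumption (one line): gibberellane numbering (C1–C19, no C20) is used; on the two-carbon bridge of a bicyclo[3.2.1]octane "exo" means syn to the one-carbon bridge and "endo" means facing the three-carbon bridge.

## Structural features

The target is a 20-nor-gibberellane. Cyclohexane ring A (C1–C5, C10) is bridged on its α face by a γ-lactone from C19 on C4 to the oxygen on C10; cyclopentane ring B (C5, C6, C8, C9, C10) carries the free C7 acid on C6; rings C and D form a bicyclo[3.2.1]octane with bridgeheads C8 and C13, a one-carbon bridge C14, a two-carbon bridge C15–C16 and a three-carbon bridge C9–C11–C12. Of nine stereocentres, seven (C3, C4, C5, C6, C8, C9, C10) form an unbroken chain that contains three fully substituted carbons (C4, C8, C10); the other two (C13, C16) lie in ring D. C13 is a plain CH bridgehead, and C16 is a tertiary carbinol with the hydroxyl endo (towards C11–C12) and the methyl C17 exo (towards C14), that is (16S). Two elements are fragile: the 3β-hydroxy lactone, a β-hydroxy carbonyl unit that epimerises at C3 by retro-aldol/aldol in base, and the tertiary C16–OH, which ionises in strong acid. The skeleton and seven stereocentres can be taken from fermentation-derived gibberellic acid, so the real difficulties are the oxygen on bridgehead C13 of that feedstock, where no substitution or elimination is possible, and the C16 configuration, which is opposite to the one hydration of a 16-ene would give. The key step exploits the isomeric bicyclo[3.2.1]octane in which C12 sits on C16 (bridgeheads C8 and C16): there C13 is a secondary carbon on the two-carbon bridge, and an exo leaving group on it is antiperiplanar to the C16–C12 bond, so ionisation returns C12 to C13 and rebuilds ring C without oxygen at C13.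

## Logic of the disconnections

16 ⇒ 14. The two O–CH2 bonds of the benzyl ester and the benzyl acetal are cut. Both fall to hydrogenolysis under neutral conditions, which avoids base (C3 retro-aldol) and acid (C16 carbinol). The gain is a single, last deprotection. The demand is that no C=C remains in the skeleton at that stage, which holds.

14 ⇒ 12 + 13. The C16–C17 bond is cut. The required carbinol (OH endo, CH3 exo) is the epimer of any cation-capture or hydration product, but it is what exo attack of a methyl nucleophile on the 16-ketone gives. The C16 stereocentre is thereby reduced to a facial selectivity. The forward step must avoid enolisation towards C15 and leave the ester and lactone alone; this is why the 3-oxygen is carried as an ether and not as an ester.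

12 ⇒ 10. The C16=O is traced to the exocyclic C16=C17 alkene, because that alkene is what the cationic shift delivers. The forward cleavage must spare the benzylic C–H bonds of both protecting groups.

10 ⇒ 9 (key). The C12–C13 bond is cut and C12 is reconnected to C16, with an exo sulfonate on C13. This turns removal of a bridgehead oxygen into ionisation of a secondary sulfonate. The gain is that C13 now carries its oxygen on a carbon that can come from a ketone. The forward step needs the exo configuration for antiperiplanar assistance, a buffered, non-nucleophilic ionising medium, and proton loss from C17.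

9 ⇒ 8 ⇒ 7 ⇒ 6. The S–O bond, then the C13–H bond, then the O3–CH2 bond are removed. The exo alcohol cannot be expected from a kinetic hydride, which would approach the ketone from the exo face, so the reduction is run under thermodynamic control. The 3-hydroxyl must be masked beforehand, since otherwise two secondary alcohols would compete in the reduction-equilibration and the sulfonylation.

6 ⇒ 5. The C12–C16 bond is cut and C12 is returned to C13, which restores the native 13-hydroxy-16-ene. The forward step is a proton-triggered semipinacol shift. It requires a saturated ring A, because the 1-ene allylic lactone does not survive acid.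

5 ⇒ 4 ⇒ 3 ⇒ 2. The C1–C2 unsaturation and the C3 alcohol are restored via the 3-ketone and the 3-enone. Catalytic hydrogenation is excluded because the 16-ene is needed for the shift. The forward demands are 1,4-selective hydride delivery and then equatorial hydride delivery to reset 3β.

2 ⇒ 1. The ester C–O bond is cut. A benzyl ester tolerates every later step and leaves with the acetal. The esterification must use a base mild enough not to isomerise ring A.

## Other disconnections considered

Alternative 1: The cut removes C3–C4 and C5–C10, so rings A and B are opened together. The precursor is triene A1, a C/D bicyclo[3.2.1]octane with a 1,4-bis(silyloxy)diene (C10=C1–C2=C3) on C9 and a Z-2-methyl enoate (C5=C4) on C6. Heating A1 would close both rings in a type 1 intramolecular Diels–Alder reaction to cycloadduct A2.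
- In favour: two C–C bonds, two rings and four stereocentres (C3, C4, C5, C10) would arise in one concerted suprafacial step. The Z enoate translates into the cis relation of C19 and C6, and the C10 oxygen and C19 ester are placed for the lactone.
- Against, here: A1 must be made enantiopure from scratch with C6, C8, C9, C13 and C16 in place. The diene terminus C10 is fully substituted, the dienophile is trisubstituted, and the trans relation of H-5 and O-10 needs one specific endo/exo and facial mode for which the three-atom tether gives little bias. Afterwards the 1-ene must be hydrogenated, two silyl groups removed, the lactone closed and an ester cleaved.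
- Comparison: structurally, the chosen plan inherits exactly the centres this cycloaddition must create and makes only C13 and C16. Mechanistically, the pericyclic step is stereospecific and free of the cation-partitioning problem of step 9. In bonds, rings and stereocentres per step, in independence from a fermentation feedstock and in openness to ring-A analogues, alternative 1 is the better. In step economy to this target the chosen plan (12 steps from a commercial compound) should be far shorter.

Alternative 2: The cut is C11–C12. The precursor is diene A3, a spirocyclic A/B/D system with C8 as spiro atom and a vinyl group on each of C9 and C13. (H2IMes)(PCy3)Cl2Ru=CHPh (second-generation Grubbs catalyst) would join the vinyl groups with loss of ethene to the 11-ene A4, a bicyclo[3.2.1]oct-2-ene; alkene hydrogenation and ester cleavage would follow.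
- In favour: the conditions are neutral and tolerate the free hydroxyls and the lactone, so no protecting groups are needed. No stereocentre or regiochemical choice is at stake in the ring closure.
- Against, here: all nine stereocentres, including the quaternary spiro C8 and the C16 carbinol, must already be in A3, so the difficulty is moved, not solved. Both vinyl groups must reach pseudo-axial positions, the bridged alkene is strained, and oligomerisation competes. Cleavage of the methyl ester next to the free 3β-hydroxy lactone exposes C3 to retro-aldol epimerisation.
- Comparison: structurally, the chosen plan uses a C/D bicycle that already exists. Mechanistically, metathesis is the equal or the better of step 9 in functional-group tolerance and in having no selectivity question of its own. Step economy is decided by access to A3, which should take many more steps than the whole chosen route.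

Alternative 3: The cut is C13–C16. The precursor is tricyclic enone A5: ring C is a 13-en-12-one and C8 carries a 2-oxopropyl chain (C15, C16=O, C17). [(Ph3P)CuH]6 (monovalent copper) would add hydride to C14, and the C13 copper enolate would add to the methyl ketone, closing ring D to the β-hydroxy ketone A6.
- In favour: C13 and C16 would be set in one step. The chelated copper aldolate puts the new hydroxyl on the side of the C12 carbonyl, that is endo, with methyl exo, which is the target configuration. On this point alternative 3 is better than the chosen plan, which needs two steps (oxidative cleavage and organometallic addition) and relies on steric approach control.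
- Against, here: the C12 carbonyl must then be removed next to a tertiary aldol that can revert or dehydrate, which costs about three operations. A5 needs rings A and B with six contiguous stereocentres and the quaternary C8, made from scratch or by a long degradation. Simple conjugate reduction without aldol closure competes.
- Comparison: structurally, the chosen plan avoids both the extra C12 oxygen and the synthesis of the A/B core. Mechanistically, the closed chelated transition state is an advantage for C16. In step economy the chosen plan should be clearly shorter.

Key step: step 9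

## Route

Step 1
Reactants: 1 gibberellic acid (gibberellin A3)
Product: 2 gibberellin A3 benzyl ester
Conditions: BnBr, KHCO3, DMF, 20 °C
Reagents that add atoms: benzyl bromide, BrCc1ccccc1
Why: Carboxylate O-alkylation (SN2 esterification); bicarbonate is too weak to trigger the alkaline lactone migration of ring A or to alkylate the hydroxyls, and no stereocentre is touched.

Step 2
Reactants: 2 gibberellin A3 benzyl ester
Product: 3 3-dehydrogibberellin A3 benzyl ester (3-oxo-1-ene)
Conditions: MnO2 (activated, excess), CH2Cl2, 20 °C
Reagents that add atoms: none
Why: Allylic alcohol oxidation with manganese dioxide; the tertiary 13-OH and the unconjugated 16-ene are inert, and the C3 stereocentre is erased on purpose, to be reset in step 4.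

Step 3
Reactants: 3 3-dehydrogibberellin A3 benzyl ester
Product: 4 3-dehydrogibberellin A1 benzyl ester (saturated 3-ketone)
Conditions: [(Ph3P)CuH]6 (0.4 equiv), H2O (2 equiv), benzene–THF, 20 °C
Reagents that add atoms: none
Why: Conjugate reduction by the copper hydride [(Ph3P)CuH]6: hydride goes to the β-carbon C1, water protonates the copper enolate, and the isolated 16-ene, which any catalytic hydrogenation would also saturate, is untouched; no new stereocentre.

Step 4
Reactants: 4 3-dehydrogibberellin A1 benzyl ester
Product: 5 gibberellin A1 benzyl ester (3β,13-diol, 16-ene)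
Conditions: K[HB(s-Bu)3] (2.5 equiv), THF, −78 °C; aq NH4Cl
Reagents that add atoms: none
Why: Ketone reduction by a hindered trialkylborohydride: the axial (β-face) path to C3 is closed by the 1,3-diaxial hydrogens on C1 and C5, so hydride should arrive equatorially and leave the hydroxyl axial, 3β and cis to C18; the low temperature protects the β-keto lactone from retro-Claisen cleavage.

Step 5
Reactants: 5 gibberellin A1 benzyl ester
Product: 6 shifted ketone (3β-hydroxy-16-methyl-13-oxo isomer with C12 bonded to C16; bridgeheads C8 and C16, one-carbon bridge C15, two-carbon bridge C14–C13; benzyl ester, 19,10-lactone)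
Conditions: TsOH·H2O (0.5 equiv), CH2Cl2, 40 °C
Reagents that add atoms: none
Why: Acid-triggered semipinacol (Wagner–Meerwein) rearrangement: protonation of C17 gives the C16 cation, the C13–C12 bond aligned with the empty orbital shifts to C16 under the push of the 13-OH lone pair, and proton loss leaves the C13 ketone; the new quaternary C16 is a bridgehead whose configuration is fixed by the bridged framework, and the saturated ring A, unlike the 1-ene, tolerates the acid.

Step 6
Reactants: 6 shifted ketone
Product: 7 3-O-benzyloxymethyl ether of the shifted ketone
Conditions: BnOCH2Cl, i-Pr2NEt, Bu4NI (cat.), CH2Cl2, 40 °C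
Reagents that add atoms: benzyl chloromethyl ether, ClCOCc1ccccc1
Why: O-alkylation with a reactive α-chloro ether (acetal formation) works on the hindered axial alcohol under an amine base too weak to start a retro-aldol; an ether is chosen over an ester so that it ignores the organometallic of step 11 and leaves with the benzyl ester in step 12.

Step 7
Reactants: 7 3-O-benzyloxymethyl ether of the shifted ketone
Product: 8 13-exo alcohol of the shifted skeleton (13S; OH syn to C15, H endo)
Conditions: {[Ph4(η5-C4CO)]2H}Ru2(CO)4(μ-H) (2 mol%), i-PrOH–toluene, 80 °C, run to equilibrium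
Reagents that add atoms: none
Why: Reversible transfer hydrogenation (the principle of a Meerwein–Ponndorf–Verley equilibration) puts the C13 carbinol under thermodynamic control: an endo hydroxyl would sit in a 1,3-diaxial-type contact with the axial C11–H under the two-carbon bridge, so the exo epimer should predominate, whereas a kinetic borohydride would attack the open exo face and give mainly the endo alcohol; residual endo epimer is separated or sent through the fallback.

Step 8
Reactants: 8 13-exo alcohol
Product: 9 13-exo methanesulfonate of the shifted skeleton (3-O-benzyloxymethyl ether, benzyl ester)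
Conditions: MsCl, Et3N, CH2Cl2, −20 °C; used crude
Reagents that add atoms: methanesulfonyl chloride, CS(=O)(=O)Cl
Why: Sulfonylation via sulfene forms the O–S bond without touching C13–O, so the exo configuration is retained; low temperature and immediate use avoid premature ionisation.

Step 9
Reactants: 9 13-exo methanesulfonate
Product: 10 gibberellin A4 benzyl ester 3-O-benzyloxymethyl ether (13-deoxy 16-ene)
Conditions: 2,6-lutidine (3 equiv), (CF3)2CHOH, 40 °C
Reagents that add atoms: none
Why: Buffered solvolysis with σ-participation: the exo C13–O bond ionises in the strongly ionising, weakly nucleophilic fluoro alcohol with backside help from the antiperiplanar C16–C12 bond. C12 thereby moves from C16 to C13, which restores the C12–C13 bond and leaves the tertiary C16 cation of the gibberellane, and 2,6-lutidine removes a C17 proton to give the exocyclic alkene. The closest known reaction type is the solvolytic Wagner–Meerwein rearrangement of exo-2-norbornyl-type and beyeranyl 16-sulfonates to kauranoid 16-enes, the reverse of step 5. Ring C (C8–C9–C11–C12–C13–C14) is closed not by an end-on cyclisation but by a suprafacial 1,2-alkyl shift, during which the six-membered ring through C15 contracts to the five-membered ring D. The new stereocentre C13 forms with inversion (C12 enters endo as the mesylate leaves exo) and, as a bridgehead, can only take the natural configuration; C16 ceases to be a stereocentre. Migration of C12 rather than C15 or methyl is secured by the exo leaving group (roughly anti to C16–C12, roughly perpendicular to C16–C15, gauche to C16–CH3) and by the cyclobutane that a C15 shift would create. Proton loss from C17 rather than capture or C15 deprotonation is favoured by the non-nucleophilic medium, the hindered base, three accessible methyl hydrogens and the strain of a double bond inside the five-membered ring; the buffer also prevents re-protonation of the alkene and protects the acetal. The benzyl ester, the acetal and every ring A and B stereocentre are spectators.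

Step 10
Reactants: 10 gibberellin A4 benzyl ester 3-O-benzyloxymethyl ether
Product: 12 17-nor-16-ketone (16-oxo-17-norgibberellin A4 benzyl ester 3-O-benzyloxymethyl ether), via 16,17-diol 11 (not isolated)
Conditions: OsO4 (2 mol%), NaIO4 (4 equiv), 2,6-lutidine, dioxane–H2O (3:1), 20 °C
Reagents that add atoms: osmium tetroxide, O=[Os](=O)(=O)=O; sodium periodate, [Na+].[O-]I(=O)(=O)=O
Why: Lemieux–Johnson oxidative cleavage: OsO4 dihydroxylates the only alkene from the exo face and periodate cleaves the diol to the ketone and formaldehyde; unlike ozone this does not threaten the benzylic C–H bonds of the two protecting groups.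

Step 11
Reactants: 12 17-nor-16-ketone; 13 methylmagnesium bromide
Product: 14 (16S)-16-hydroxy-16,17-dihydrogibberellin A4 benzyl ester 3-O-benzyloxymethyl ether (16-OH endo, 16-CH3 exo)
Conditions: CeCl3 (anhydrous, 1.5 equiv), THF, −78 °C; aq NH4Cl
Reagents that add atoms: none
Why: 1,2-Addition of the organocerium reagent MeCeCl2, formed in the flask from MeMgBr and CeCl3: the nucleophile should approach the exo face (C14 side), because the endo face is screened by the axial C11–H under the two-carbon bridge, which places methyl exo and hydroxyl endo (16S), the epimer of any hydration product; the weakly basic cerium reagent suppresses enolisation towards C15 and spares the hindered ester and lactone at −78 °C.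

Step 12
Reactants: 14 protected (16S)-carbinol
Product: 16 (16S)-16-hydroxy-16,17-dihydrogibberellin A4 (target), via 3-O-hydroxymethyl hemiacetal 15 (not isolated)
Conditions: H2 (1 atm), Pd(OH)2/C, EtOAc–MeOH, 20 °C
Reagents that add atoms: none
Why: Hydrogenolysis of the benzyl ester and of the benzyl acetal, whose hemiacetal then loses formaldehyde; the conditions are neutral, so C3 cannot epimerise by retro-aldol and the C16 carbinol cannot ionise, and the molecule has no C=C or allylic C–O left to reduce.

## Compound list

1 | gibberellic acid (gibberellin A3) | C[C@@]12C(=O)O[C@]3(C=C[C@@H]1O)[C@@H]1CC[C@]4(O)C[C@]1(CC4=C)[C@@H](C(=O)O)[C@@H]32 | starting material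
2 | gibberellin A3 benzyl ester | C[C@@]12C(=O)O[C@]3(C=C[C@@H]1O)[C@@H]1CC[C@]4(O)C[C@]1(CC4=C)[C@@H](C(=O)OCc5ccccc5)[C@@H]32 | intermediate
3 | 3-dehydrogibberellin A3 benzyl ester (3-oxo-1-ene) | C[C@@]12C(=O)O[C@]3(C=CC1=O)[C@@H]1CC[C@]4(O)C[C@]1(CC4=C)[C@@H](C(=O)OCc5ccccc5)[C@@H]32 | intermediate
4 | 3-dehydrogibberellin A1 benzyl ester (saturated 3-ketone) | C[C@@]12C(=O)O[C@]3(CCC1=O)[C@@H]1CC[C@]4(O)C[C@]1(CC4=C)[C@@H](C(=O)OCc5ccccc5)[C@@H]32 | intermediate
5 | gibberellin A1 benzyl ester | C[C@@]12C(=O)O[C@]3(CC[C@@H]1O)[C@@H]1CC[C@]4(O)C[C@]1(CC4=C)[C@@H](C(=O)OCc5ccccc5)[C@@H]32 | intermediate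
6 | shifted ketone: 3β-hydroxy-16-methyl-13-oxo isomer with C12 on C16, benzyl ester | C[C@@]12C(=O)O[C@]3(CC[C@@H]1O)[C@@H]1CC[C@]4(C)C(=O)C[C@]1(C4)[C@@H](C(=O)OCc5ccccc5)[C@@H]32 | intermediate
7 | 3-O-benzyloxymethyl ether of the shifted ketone | C[C@@]12C(=O)O[C@]3(CC[C@@H]1OCOCc6ccccc6)[C@@H]1CC[C@]4(C)C(=O)C[C@]1(C4)[C@@H](C(=O)OCc5ccccc5)[C@@H]32 | intermediate
8 | 13-exo alcohol (13S) of the shifted skeleton, 3-O-benzyloxymethyl ether, benzyl ester | C[C@@]12C(=O)O[C@]3(CC[C@@H]1OCOCc6ccccc6)[C@@H]1CC[C@]4(C)[C@@H](O)C[C@]1(C4)[C@@H](C(=O)OCc5ccccc5)[C@@H]32 | intermediate
9 | 13-exo methanesulfonate of the shifted skeleton, 3-O-benzyloxymethyl ether, benzyl ester | C[C@@]12C(=O)O[C@]3(CC[C@@H]1OCOCc6ccccc6)[C@@H]1CC[C@]4(C)[C@@H](OS(C)(=O)=O)C[C@]1(C4)[C@@H](C(=O)OCc5ccccc5)[C@@H]32 | intermediate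
10 | gibberellin A4 benzyl ester 3-O-benzyloxymethyl ether (13-deoxy 16-ene) | C[C@@]12C(=O)O[C@]3(CC[C@@H]1OCOCc6ccccc6)[C@@H]1CC[C@@H]4C[C@]1(CC4=C)[C@@H](C(=O)OCc5ccccc5)[C@@H]32 | intermediate
11 | 16-exo-hydroxy-16,17-diol of 10 | C[C@@]12C(=O)O[C@]3(CC[C@@H]1OCOCc6ccccc6)[C@@H]1CC[C@@H]4C[C@]1(C[C@@]4(CO)O)[C@@H](C(=O)OCc5ccccc5)[C@@H]32 | intermediate (not isolated)
12 | 16-oxo-17-norgibberellin A4 benzyl ester 3-O-benzyloxymethyl ether | C[C@@]12C(=O)O[C@]3(CC[C@@H]1OCOCc6ccccc6)[C@@H]1CC[C@@H]4C[C@]1(CC4=O)[C@@H](C(=O)OCc5ccccc5)[C@@H]32 | intermediate
13 | methylmagnesium bromide | C[Mg]Br | starting material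
14 | (16S)-16-hydroxy-16,17-dihydrogibberellin A4 benzyl ester 3-O-benzyloxymethyl ether | C[C@@]12C(=O)O[C@]3(CC[C@@H]1OCOCc6ccccc6)[C@@H]1CC[C@@H]4C[C@]1(C[C@]4(C)O)[C@@H](C(=O)OCc5ccccc5)[C@@H]32 | intermediate
15 | 3-O-hydroxymethyl hemiacetal of the target acid | C[C@@]12C(=O)O[C@]3(CC[C@@H]1OCO)[C@@H]1CC[C@@H]4C[C@]1(C[C@]4(C)O)[C@@H](C(=O)O)[C@@H]32 | intermediate (not isolated)
16 | (16S)-16-hydroxy-16,17-dihydrogibberellin A4 (16-OH endo, 16-CH3 exo) | C[C@@]12C(=O)O[C@]3(CC[C@@H]1O)[C@@H]1CC[C@@H]4C[C@]1(C[C@]4(C)O)[C@@H](C(=O)O)[C@@H]32 | target

## Step count and risks

Total: 12 steps. Longest linear sequence: 12 steps (1 to 16); 13 is a purchased reagent.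

Step 9 (key step). The most likely failure is partitioning of the C16 cation: proton loss from C15 instead of C17, or capture of the cation by mesylate or solvent on the exo face, would divert material. Ionisation would also be slow for any endo sulfonate carried in. Fallback: leave the cationic round trip and remove the C13 oxygen by radical chemistry. Setting out from 5, selective acetalisation of the secondary 3-hydroxyl (BnOCH2Cl, i-Pr2NEt) would give gibberellin A1 benzyl ester 3-O-benzyloxymethyl ether F1. Acylation of the tertiary 13-hydroxyl with methyl chlorooxoacetate and DMAP would give the 13-(methyl oxalate) F2. Bu3SnH/AIBN in hot toluene (a Barton–McCombie-type reduction of a tertiary oxalate; the bridgehead radical cannot rearrange) should then lead to 10, where the route is rejoined.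

Step 7. The risk is an insufficient thermodynamic bias, or slow hydrogen transfer at a ketone flanked by a quaternary carbon, so that the mixture stays rich in the endo alcohol. Fallback: accept the kinetic epimer and drop the need for assistance. From 7, NaBH4 (MeOH–THF, 0 °C) should give the 13-endo alcohol F3 by exo attack. Tf2O with 2,6-di-tert-butyl-4-methylpyridine in CH2Cl2 (−40 to 20 °C) would convert it into the 13-endo triflate F4, which is not isolated. A triflate ionises without neighbouring-group help, and in the free C13 cation the C16–C12 bond lies parallel to the empty orbital, so the same shift and proton loss should deliver 10 directly.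

Step 4. The risk is poor facial selectivity at C3 (axial hydride delivery would give the 3α alcohol) and base-induced cleavage of the β-keto lactone. Fallback: avoid a C3 ketone altogether. From 1, partial hydrogenation over Pd/BaSO4 in pyridine–THF (the classical poisoned-catalyst saturation of the ring-A alkene; it keeps the native 3β-hydroxyl but loses material to hydrogenolysis of the allylic lactone and to over-reduction of the 16-ene) would give gibberellin A1 F5. Benzylation as in step 1 returns to 5.

Step 11. The risks are enolisation of the ketone towards C15, erosion of exo-face selectivity, and attack on the benzyl ester if the temperature rises. Fallback: build the carbinol through an epoxide. From 12, dimethylsulfonium methylide (Me3S+ I−, KN(SiMe3)2, THF, −10 °C; Corey–Chaykovsky) should add irreversibly from the exo face to give the spiro-oxirane F6 with oxygen endo. Sodium phenylselenide (PhSeSePh, NaBH4, EtOH) would open it at the CH2 terminus to the β-hydroxy selenide F7. Bu3SnH/AIBN then removes selenium and gives 14.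

## Further compounds

F1 | step 9 | gibberellin A1 benzyl ester 3-O-benzyloxymethyl ether | C[C@@]12C(=O)O[C@]3(CC[C@@H]1OCOCc6ccccc6)[C@@H]1CC[C@]4(O)C[C@]1(CC4=C)[C@@H](C(=O)OCc5ccccc5)[C@@H]32
F2 | step 9 | 13-(methyl oxalate) of F1 | C[C@@]12C(=O)O[C@]3(CC[C@@H]1OCOCc6ccccc6)[C@@H]1CC[C@]4(OC(=O)C(=O)OC)C[C@]1(CC4=C)[C@@H](C(=O)OCc5ccccc5)[C@@H]32
F3 | step 7 | 13-endo alcohol of the shifted skeleton (C13 epimer of 8) | C[C@@]12C(=O)O[C@]3(CC[C@@H]1OCOCc6ccccc6)[C@@H]1CC[C@]4(C)[C@H](O)C[C@]1(C4)[C@@H](C(=O)OCc5ccccc5)[C@@H]32
F4 | step 7 | 13-endo trifluoromethanesulfonate of F3 | C[C@@]12C(=O)O[C@]3(CC[C@@H]1OCOCc6ccccc6)[C@@H]1CC[C@]4(C)[C@H](OS(=O)(=O)C(F)(F)F)C[C@]1(C4)[C@@H](C(=O)OCc5ccccc5)[C@@H]32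
F5 | step 4 | gibberellin A1 | C[C@@]12C(=O)O[C@]3(CC[C@@H]1O)[C@@H]1CC[C@]4(O)C[C@]1(CC4=C)[C@@H](C(=O)O)[C@@H]32
F6 | step 11 | 16,17-epoxide with oxygen endo (spiro-oxirane from 12) | C[C@@]12C(=O)O[C@]3(CC[C@@H]1OCOCc6ccccc6)[C@@H]1CC[C@@H]4C[C@]1(C[C@@]47CO7)[C@@H](C(=O)OCc5ccccc5)[C@@H]32
F7 | step 11 | 16-endo-hydroxy-17-phenylselanyl derivative | C[C@@]12C(=O)O[C@]3(CC[C@@H]1OCOCc6ccccc6)[C@@H]1CC[C@@H]4C[C@]1(C[C@]4(C[Se]c7ccccc7)O)[C@@H](C(=O)OCc5ccccc5)[C@@H]32
A1 | alternative 1 | Diels–Alder triene: C/D bicycle with the bis(silyloxy)diene on C9 and the Z-2-methyl enoate on C6 | COC(=O)/C(C)=C\[C@H](C(=O)OC)[C@@]12C[C@@H](CC[C@H]1/C(O[Si](CC)(CC)CC)=C/C=C/O[Si](C)(C)C(C)(C)C)[C@@](C)(O)C2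
A2 | alternative 1 | cycloadduct: tetracyclic 1-ene, 3-OTBS, 10-OTES, 7,19-dimethyl ester | C[C@@]1(C(=O)OC)[C@@H](O[Si](C)(C)C(C)(C)C)C=C[C@@]2(O[Si](CC)(CC)CC)[C@@H]3CC[C@@H]4C[C@]3(C[C@]4(C)O)[C@@H](C(=O)OC)[C@H]12
A3 | alternative 2 | spirocyclic 9,13-divinyl metathesis precursor (methyl ester) | C[C@@]12C(=O)O[C@]3(CC[C@@H]1O)[C@H](C=C)[C@]1(C[C@@H](C=C)[C@@](C)(O)C1)[C@@H](C(=O)OC)[C@@H]32
A4 | alternative 2 | 11-ene of the target methyl ester | C[C@@]12C(=O)O[C@]3(CC[C@@H]1O)[C@@H]1C=C[C@@H]4C[C@]1(C[C@]4(C)O)[C@@H](C(=O)OC)[C@@H]32
A5 | alternative 3 | 13-en-12-one with 2-oxopropyl on C8 (3-OTBS, methyl ester) | C[C@@]12C(=O)O[C@]3(CC[C@@H]1O[Si](C)(C)C(C)(C)C)[C@@H]1CC(=O)C=C[C@]1(CC(C)=O)[C@@H](C(=O)OC)[C@@H]32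
A6 | alternative 3 | 12-oxo derivative of the target 3-OTBS ether methyl ester | C[C@@]12C(=O)O[C@]3(CC[C@@H]1O[Si](C)(C)C(C)(C)C)[C@@H]1CC(=O)[C@@H]4C[C@]1(C[C@]4(C)O)[C@@H](C(=O)OC)[C@@H]32
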